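The cyclohexane ring is disconnected at C1–C6 (ring CH2 to the side-chain-bearing CH) and at C2–C3 (the C–C bond of the trisubstituted epoxide). Both bonds form in one vinylsulfonium epoxy-annulation: the carbanion of an acyclic β-keto sulfone (C6) adds to diphenyl vinyl sulfonium triflate, and the ylide so formed (C2) attacks a methyl ketone (C3), closing ring and cis-fused methyl epoxide together. The step exploits the C1H2–C2H(O)–C3(O)CH3 epoxide unit and the fact that C6 is α to C7, the later exocyclic methylene carbon, which can be a ketone. The precursor takes C4/C5 from D-erythrose and C8 from (S)-glycidate.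

Key step: step 9

Remark (numbering used here): ring C1 = CH2, C2 = epoxide CH, C3 = epoxide C(CH3), C4 = CH(OAng), C5 = CH(OH), C6 = CH bearing the side chain; side chain C7 = C(=CH2), C8 = CH(OAng), C9 = CH2, C10/C11 = dimethyloxirane carbons. In the target C2 is S, C3 S, C4 R, C5 R, C6 S, C8 S, C10 R; the epoxide oxygen, both ring oxygens and the side chain lie on one face.

Assumption: 1, 5, 6, 12, 19 and the D-fructose-derived Shi ketone are purchased; 1 is otherwise one i-Bu2AlH reduction away from the commercial erythronolactone acetonide.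

Step 1
Reactants: 1 2,3-O-isopropylidene-D-erythrose
Product: 2 1-[(4S,5R)-5-(hydroxymethyl)-2,2-dimethyl-1,3-dioxolan-4-yl]ethanol (carbinol epimers)
Conditions: MeMgBr (3 equiv), THF, 0 °C → rt; aq. NH4Cl
Reagents that add atoms: methylmagnesium bromide, C[Mg]Br
Why: Grignard addition to the open-chain aldehyde form of the lactol (the first equivalent deprotonates it); the new carbinol centre forms unselectively, which is harmless because it becomes the C3 ketone in step 8.

Step 2
Reactants: 2 methyl carbinol diol
Product: 3 1-[(4S,5S)-2,2-dimethyl-5-(phenylsulfanylmethyl)-1,3-dioxolan-4-yl]ethanol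
Conditions: PhSSPh, n-Bu3P, pyridine, rt
Reagents that add atoms: diphenyl disulfide, c1ccc(SSc2ccccc2)cc1
Why: Phosphine–disulfide redox thioetherification (alkoxyphosphonium formation, then SN2 by thiolate) is selective for the primary hydroxyl, and the strongly nucleophilic thiolate should outrun cyclisation by the secondary hydroxyl.

Step 3
Reactants: 3 primary phenyl sulfide
Product: 4 1-[(4S,5S)-2,2-dimethyl-5-(phenylsulfonylmethyl)-1,3-dioxolan-4-yl]ethanol
Conditions: H2O2 (30 % aq.), (NH4)6Mo7O24·4H2O (cat.), EtOH, 0 °C → rt
Reagents that add atoms: hydrogen peroxide, OO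
Why: Molybdate-catalysed peroxide oxidation of sulfide to sulfone leaves the secondary alcohol and the acetonide untouched.

Step 4
Reactants: 5 methyl (S)-glycidate; 6 2-methylprop-1-enylmagnesium bromide
Product: 7 methyl (S)-2-hydroxy-5-methylhex-4-enoate
Conditions: CuI (10 mol %), THF, −40 → −20 °C; aq. NH4Cl
Reagents that add atoms: none
Why: Copper-catalysed Grignard opening of the glycidic ester at its terminal carbon (SN2) leaves the oxygen-bearing stereocentre of 5 untouched, so C8 is delivered as S.

Step 5
Reactants: 7 hydroxy ester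
Product: 8 methyl (S)-5-methyl-2-(triethylsilyloxy)hex-4-enoate
Conditions: TESCl, imidazole, CH2Cl2, 0 °C → rt
Reagents that add atoms: chlorotriethylsilane, CC[Si](Cl)(CC)CC
Why: Standard silylation of a secondary alcohol; TES is chosen because it is later removed together with the acetonide in step 12.

Step 6
Reactants: 8 TES-protected ester
Product: 9 (S)-5-methyl-2-(triethylsilyloxy)hex-4-enal
Conditions: i-Bu2AlH (1.1 equiv), CH2Cl2, −78 °C; Rochelle salt
Reagents that add atoms: none
Why: Partial reduction of an α-silyloxy ester stops at the chelated aluminium hemiacetal at −78 °C and releases the aldehyde on work-up without epimerisation.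

Step 7
Reactants: 4 hydroxy sulfone; 9 α-silyloxy aldehyde
Product: 10 β-hydroxy sulfone diol (mixture at the three carbinol and sulfonyl-bearing centres)
Conditions: 4, n-BuLi (2.1 equiv), THF, −78 °C; then 9, −78 °C; AcOH quench at −78 °C
Reagents that add atoms: none
Why: Julia-type addition of the α-sulfonyl carbanion (as its alkoxide dianion) to the aldehyde is fast at −78 °C, which keeps β-elimination of the acetonide oxygen and silyl migration in check; the new centres are inconsequential because two are oxidised in step 8 and the third becomes the planar carbanion of step 9.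

Step 8
Reactants: 10 β-hydroxy sulfone diol
Product: 11 diketo sulfone CH3CO–C4H(O)–C5H(O)–C6H(SO2Ph)–C7O–C8H(OTES)–prenyl with C4/C5 as cis-acetonide (C6 labile)
Conditions: Dess–Martin periodinane (3 equiv), NaHCO3, CH2Cl2, rt
Reagents that add atoms: none
Why: Dess–Martin oxidation converts both secondary alcohols in one operation, giving the C3 methyl ketone and the C7 ketone of the β-keto sulfone, and the buffered conditions spare acetonide and TES ether.

Step 9
Reactants: 11 diketo sulfone; 12 diphenyl vinyl sulfonium triflate
Product: 15 cis-epoxide-fused cyclohexane bearing the 4,5-acetonide and at C6 both phenylsulfonyl and the (S)-α-silyloxy acyl group (C6 epimers), via sulfonium ylide 13 (not isolated), via betaine 14 (not isolated)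
Conditions: 12 (1.3 equiv), DBU (1.2 equiv), CH2Cl2, 0 °C → rt
Reagents that add atoms: none
Why: DBU deprotonates only the β-keto sulfone C6–H of 11; the stabilised carbanion adds to the CH2 terminus of 12 (C1–C6 bond) to give ylide 13, whose carbanion C2 attacks the methyl ketone carbon (C2–C3 bond) to give betaine 14, and the alkoxide then displaces Ph2S to close the epoxide. The closest known reaction type is the vinylsulfonium epoxy-annulation of nucleophiles tethered to a ketone, a conjugate addition followed by an intramolecular Corey–Chaykovsky epoxidation. The cyclohexane closes 6-exo-trig at the C3 carbonyl and the oxirane 3-exo-tet at C2 with inversion, which enforces the cis ring fusion and sets C2 and C3 together. The face of C3 is controlled by the C4 stereocentre: in a chair-like transition state the C4–O bond lies anti to the forming C2–C3 bond (polar Felkin–Anh) and the C3 methyl is equatorial, away from the axial C5 oxygen, so the epoxide oxygen ends cis to the C4 and C5 oxygens (C2 S, C3 S). The step needs C-alkylation at C6 in preference to reaction of the methyl ketone enolates, and no loss of the β-alkoxy group: the far higher acidity of the β-keto sulfone secures the first, and the doubly stabilised carbanion, for which alkoxide expulsion is reversible and unfavourable, the second. C6 forms as an epimeric mixture that converges in step 10.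

Step 10
Reactants: 15 annulated β-keto sulfone
Product: 16 ketone with C6–H, the acyl group cis to the C5 oxygen
Conditions: SmI2 (2.5 equiv), THF–MeOH, −78 °C
Reagents that add atoms: none
Why: Reductive desulfonylation of the β-keto sulfone by electron transfer gives an exocyclic samarium enolate that is protonated by methanol under kinetic control on the face opposite the adjacent C5 acetonide oxygen (kinetic ketonisation of exocyclic enolates gives the cis-1,2 isomer), setting C6.

Step 11
Reactants: 16 ketone
Product: 17 C7 exocyclic methylene compound (acetonide and TES ether intact)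
Conditions: Cp2TiMe2 (3 equiv), toluene, 70 °C, dark
Reagents that add atoms: dimethyltitanocene, C[Ti](C)(C1C=CC=C1)C1C=CC=C1
Why: Petasis methylenation is non-basic, so the hindered β-alkoxy ketone should be converted to the 1,1-disubstituted alkene without epimerisation at C6 or C8 and without E1cB loss of the C5 oxygen.

Step 12
Reactants: 17 protected diene epoxide
Product: 18 triol (C4–OH, C5–OH, C8–OH) with ring epoxide, C7 methylene and prenyl alkene
Conditions: AcOH–H2O–THF (3:1:1), 45 °C
Reagents that add atoms: none
Why: Mild aqueous acid hydrolyses the cis-fused acetonide and the TES ether, while the epoxide, deactivated by the flanking C4 oxygen and out of reach of the cis hydroxyls for backside attack, should survive.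

Step 13
Reactants: 18 triol; 19 angelic acid
Product: 21 4,8-di-O-angeloyl compound with free C5–OH, via mixed anhydride 20 (not isolated)
Conditions: 19 (2.4 equiv), 2,4,6-trichlorobenzoyl chloride, Et3N, THF, rt, filter; then 18, Et3N, toluene, 70 °C
Reagents that add atoms: none
Why: Yamaguchi esterification through the mixed anhydride without a nucleophilic catalyst preserves the Z geometry, and the allylic C8 hydroxyl and the equatorial C4 hydroxyl should acylate while the axial C5 hydroxyl, flanked by two cis substituents, stays free.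

Step 14
Reactants: 21 diangelate
Product: 22 CNP0296086.3
Conditions: D-fructose-derived Shi ketone (30 mol %), Oxone, K2CO3, n-Bu4NHSO4, MeCN–dimethoxymethane–aq. Na2B4O7/Na2EDTA buffer, 0 °C
Reagents that add atoms: Oxone (potassium peroxymonosulfate, KHSO5), [K+].[O-]S(=O)(=O)OO
Why: Shi epoxidation through the chiral dioxirane (spiro transition state) attacks the electron-rich trisubstituted C10=C11 alkene in preference to the 1,1-disubstituted and conjugated alkenes, and the D-fructose-derived ketone sets C10 as R by reagent control.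

Compound list
1 | 2,3-O-isopropylidene-D-erythrose, (3aR,6aR) lactol, anomer mixture | OC1OC[C@H]2OC(C)(C)O[C@@H]12 | starting material
2 | 1-[(4S,5R)-5-(hydroxymethyl)-2,2-dimethyl-1,3-dioxolan-4-yl]ethanol, carbinol epimers | CC(O)[C@@H]1OC(C)(C)O[C@@H]1CO | intermediate
3 | 1-[(4S,5S)-2,2-dimethyl-5-(phenylsulfanylmethyl)-1,3-dioxolan-4-yl]ethanol | CC(O)[C@@H]1OC(C)(C)O[C@@H]1CSc1ccccc1 | intermediate
4 | 1-[(4S,5S)-2,2-dimethyl-5-(phenylsulfonylmethyl)-1,3-dioxolan-4-yl]ethanol | CC(O)[C@@H]1OC(C)(C)O[C@@H]1CS(=O)(=O)c1ccccc1 | intermediate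
5 | methyl (S)-glycidate | COC(=O)[C@@H]1CO1 | starting material
6 | 2-methylprop-1-enylmagnesium bromide | CC(C)=C[Mg]Br | starting material
7 | methyl (S)-2-hydroxy-5-methylhex-4-enoate | COC(=O)[C@@H](O)CC=C(C)C | intermediate
8 | methyl (S)-5-methyl-2-(triethylsilyloxy)hex-4-enoate | COC(=O)[C@@H](O[Si](CC)(CC)CC)CC=C(C)C | intermediate
9 | (S)-5-methyl-2-(triethylsilyloxy)hex-4-enal | O=C[C@@H](O[Si](CC)(CC)CC)CC=C(C)C | intermediate
10 | β-hydroxy sulfone diol: cis-dioxolane (D-erythro) carrying 1-hydroxyethyl and the CH(SO2Ph)–CH(OH)–CH(OTES)–prenyl chain, C8 S, other new centres mixed | CC(O)[C@@H]1OC(C)(C)O[C@@H]1C(S(=O)(=O)c1ccccc1)C(O)[C@@H](O[Si](CC)(CC)CC)CC=C(C)C | intermediate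
11 | diketo sulfone: cis-dioxolane (D-erythro) carrying acetyl and the CH(SO2Ph)–CO–CH(OTES)–prenyl chain, C8 S, C6 labile | CC(=O)[C@@H]1OC(C)(C)O[C@@H]1C(S(=O)(=O)c1ccccc1)C(=O)[C@@H](O[Si](CC)(CC)CC)CC=C(C)C | intermediate
12 | diphenyl vinyl sulfonium triflate | C=C[S+](c1ccccc1)c1ccccc1.[O-]S(=O)(=O)C(F)(F)F | starting material
13 | sulfonium ylide formed by C6 addition to 12 | CC(=O)[C@@H]1OC(C)(C)O[C@@H]1C(C[CH-][S+](c1ccccc1)c1ccccc1)(S(=O)(=O)c1ccccc1)C(=O)[C@@H](O[Si](CC)(CC)CC)CC=C(C)C | intermediate
14 | betaine: cyclohexane with C3 alkoxide (cis to C4–O) and trans C2 diphenylsulfonium | CC(C)=CC[C@H](O[Si](CC)(CC)CC)C(=O)C1(S(=O)(=O)c4ccccc4)C[C@@H]([S+](c5ccccc5)c5ccccc5)[C@@]([O-])(C)[C@@H]3OC(C)(C)O[C@H]13 | intermediate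
15 | annulation product: 2,3-epoxy-3-methylcyclohexane with 4,5-acetonide, epoxide and acetonide oxygens cis, C6 bearing SO2Ph and the (S)-2-(triethylsilyloxy)-5-methylhex-4-enoyl group (C6 epimers) | CC(C)=CC[C@H](O[Si](CC)(CC)CC)C(=O)C1(S(=O)(=O)c4ccccc4)C[C@@H]2O[C@]2(C)[C@@H]3OC(C)(C)O[C@H]13 | intermediate
16 | desulfonylated ketone, C6–H, acyl group cis to the C5 oxygen, other centres as in 15 | CC(C)=CC[C@H](O[Si](CC)(CC)CC)C(=O)[C@@H]1C[C@@H]2O[C@]2(C)[C@@H]3OC(C)(C)O[C@H]13 | intermediate
17 | C7 methylene compound, acetonide and TES ether retained, ring and C8 centres as in the target | CC(C)=CC[C@H](O[Si](CC)(CC)CC)C(=C)[C@@H]1C[C@@H]2O[C@]2(C)[C@@H]3OC(C)(C)O[C@H]13 | intermediate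
18 | triol: ring as in the target with free C4–OH and C5–OH, side chain with free C8–OH and prenyl alkene | CC(C)=CC[C@H](O)C(=C)[C@@H]1C[C@@H]2O[C@]2(C)[C@H](O)[C@@H]1O | intermediate
19 | angelic acid, (Z)-2-methylbut-2-enoic acid | C/C=C(/C)C(O)=O | starting material
20 | angelic 2,4,6-trichlorobenzoic mixed anhydride | C/C=C(/C)C(=O)OC(=O)c1c(Cl)cc(Cl)cc1Cl | intermediate
21 | 4,8-di-O-angeloyl compound with free C5–OH and prenyl alkene | CC(C)=CC[C@H](OC(=O)/C(C)=C\C)C(=C)[C@@H]1C[C@@H]2O[C@]2(C)[C@H](OC(=O)/C(C)=C\C)[C@@H]1O | intermediate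
22 | CNP0296086.3 | C=C([C@H](C[C@H]1OC1(C)C)OC(=O)/C(C)=C\C)[C@@H]1C[C@@H]2O[C@]2(C)[C@H](OC(=O)/C(C)=C\C)[C@@H]1O | target

Total step count: 14. Longest linear sequence: 11 steps (steps 1–3 and 7–14); steps 4–6 form the second branch, joined in step 7.

Steps most likely to fail

1. Step 9 (key step). The ylide may add to the wrong face of the C3 ketone, or be protonated and diverted into other alkylations, so that the epoxide forms trans to the C4 oxygen or the ring does not close. Fallback, from 11 back to 15: the two bonds are made separately and the epoxide oxygen is delivered by a hydroxyl group. C-Allylation of 11 (allyl bromide, K2CO3, acetone) gives the C6-allyl β-keto sulfone F1. Wittig methylenation of the unhindered C3 methyl ketone (Ph3P=CH2, THF, 0 °C) gives the isopropenyl diene F2. Ring-closing metathesis (second-generation Grubbs catalyst, CH2Cl2, 40 °C) forms the C2=C3 bond in the cyclohexene F3. AcOH–H2O–THF removes acetonide and TES ether to give the cyclohexene triol F4. VO(acac)2 with t-BuOOH (CH2Cl2, 0 °C) epoxidises the ring alkene cis to the allylic C4 hydroxyl, faster than the side-chain alkene that is only homoallylic to the C8 hydroxyl, to give the epoxy triol F5. 2,2-Dimethoxypropane with PPTS re-forms the cis-acetonide F6, and TESCl with imidazole returns 15.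

2. Step 13. Acylation may spill over to the C5 hydroxyl or stop at a mono-ester, and the angelate may migrate between the cis C4 and C5 oxygens. Fallback, from 18 back to 21: the esters are introduced one at a time and the second is directed by a tin acetal. One equivalent of 20 at room temperature esterifies only the allylic C8 hydroxyl to give the C8 mono-angelate F7. Bu2SnO (toluene, reflux, water removal) converts the cis-4,5-diol into the dibutylstannylene acetal F8, which reacts with 20 at room temperature at the equatorial C4 oxygen to give 21.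

3. Step 11. The ketone, flanked by two tertiary carbons, may react sluggishly with the titanium methylidene, and prolonged heating invites epimerisation at C6 or E1cB loss of the C5 oxygen. Fallback, from 16 back to 17: a two-stage Peterson olefination. Me3SiCH2MgCl with CeCl3 (THF, −78 °C) adds without enolisation to give the β-hydroxysilane F9, and KH (THF, 0 °C) effects syn-elimination to 17 once the carbonyl group is gone.

Further compounds
F1 | step 9 | C6-allyl β-keto sulfone | CC(=O)[C@@H]1OC(C)(C)O[C@@H]1C(CC=C)(S(=O)(=O)c1ccccc1)C(=O)[C@@H](O[Si](CC)(CC)CC)CC=C(C)C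
F2 | step 9 | isopropenyl diene | CC(=C)[C@@H]1OC(C)(C)O[C@@H]1C(CC=C)(S(=O)(=O)c1ccccc1)C(=O)[C@@H](O[Si](CC)(CC)CC)CC=C(C)C
F3 | step 9 | cyclohexene (C2=C3) with acetonide and TES ether | CC(C)=CC[C@H](O[Si](CC)(CC)CC)C(=O)C1(S(=O)(=O)c4ccccc4)CC=C(C)[C@@H]3OC(C)(C)O[C@H]13
F4 | step 9 | cyclohexene triol | CC(C)=CC[C@H](O)C(=O)C1(S(=O)(=O)c4ccccc4)CC=C(C)[C@H](O)[C@@H]1O
F5 | step 9 | epoxy triol, epoxide cis to C4–OH | CC(C)=CC[C@H](O)C(=O)C1(S(=O)(=O)c4ccccc4)C[C@@H]2O[C@]2(C)[C@H](O)[C@@H]1O
F6 | step 9 | epoxy acetonide with free C8–OH | CC(C)=CC[C@H](O)C(=O)C1(S(=O)(=O)c4ccccc4)C[C@@H]2O[C@]2(C)[C@@H]3OC(C)(C)O[C@H]13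
F7 | step 13 | C8 mono-angelate | CC(C)=CC[C@H](OC(=O)/C(C)=C\C)C(=C)[C@@H]1C[C@@H]2O[C@]2(C)[C@H](O)[C@@H]1O
F8 | step 13 | 4,5-O-dibutylstannylene acetal of the C8 mono-angelate | CC(C)=CC[C@H](OC(=O)/C(C)=C\C)C(=C)[C@@H]1C[C@@H]2O[C@]2(C)[C@@H]3O[Sn](CCCC)(CCCC)O[C@H]13
F9 | step 11 | β-hydroxysilane (C7 carbinol epimers) | CC(C)=CC[C@H](O[Si](CC)(CC)CC)C(O)(C[Si](C)(C)C)[C@@H]1C[C@@H]2O[C@]2(C)[C@@H]3OC(C)(C)O[C@H]13
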